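The target is a 6,8''-linked biflavone: an acacetin half (unit 1, rings A, C and B) and a genkwanin half (unit 2, doubly primed locants). The plan cuts the C4a–C5 bond of ring A of unit 1, a phloroglucinol with oxygen on C5, C7 and C8a, the acyl carbon C4 on C4a and C8'' on C6, which is a folded tetraketide arylated next to its ester carbon. A magnesium methoxide Claisen cyclisation of a 3-aryl-4-hydroxypyran-2-one bearing a 4-methoxycinnamoylmethyl group forms this bond, ring A and the chalcone at once, so the hindered biaryl axis stems from an arylacetate. Oxidative closure of ring C and debenzylation follow.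

Key step: step 11

Remarks on the chemistry:
- The target SMILES fixes no configuration for the hindered C6–C8'' axis, so the axis is made without stereocontrol.
- Ring letters A, B and C without primes refer to unit 1.
- Compounds 12, 17 and 18 are drawn as keto tautomers.
- Fl8 stands for the 5-(benzyloxy)-2-[4-(benzyloxy)phenyl]-7-methoxy-4-oxo-4H-chromen-8-yl group (di-O-benzylgenkwanin-8''-yl).
- Both benzyl ethers are installed before the allyl shift and the methyl ether after it, so that no alkylation after step 1 has to choose between phenols and the 5''-oxygen is not chelated during the rearrangement.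

**Step 1**
Reactants: 1 apigenin; 2 allyl bromide
Product: 3 7-(allyloxy)-5-hydroxy-2-(4-hydroxyphenyl)-4H-chromen-4-one
Conditions: K2CO3 (1.1 equiv), allyl bromide (1.05 equiv), DMF, rt
Reagents that add atoms: none
Why: Williamson etherification with about one equivalent of base and halide should alkylate the most acidic 7-OH (para to the pyranone carbonyl) in preference to the 4'-OH and the chelated 5-OH.

**Step 2**
Reactants: 3 7-(allyloxy)-5-hydroxy-2-(4-hydroxyphenyl)-4H-chromen-4-one
Product: 4 7-(allyloxy)-5-(benzyloxy)-2-[4-(benzyloxy)phenyl]-4H-chromen-4-one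
Conditions: BnBr (3 equiv), K2CO3, DMF, 70 °C
Reagents that add atoms: benzyl bromide, BrCc1ccccc1
Why: Williamson etherification under forcing conditions should benzylate both the 4'-OH and the chelated 5-OH, which also removes the hydrogen bond that would steer the next step towards C6''.

**Step 3**
Reactants: 4 7-(allyloxy)-5-(benzyloxy)-2-[4-(benzyloxy)phenyl]-4H-chromen-4-one
Product: 5 8-allyl-5-(benzyloxy)-2-[4-(benzyloxy)phenyl]-7-hydroxy-4H-chromen-4-one
Conditions: PhNEt2, 200 °C
Reagents that add atoms: none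
Why: The aromatic Claisen rearrangement ([3,3]-sigmatropic shift, then rearomatisation) of a 7-allyloxychromone without a chelated 5-OH should deliver the allyl group mainly to C8''; the C6'' isomer is the only other ortho product and would be removed by chromatography.

**Step 4**
Reactants: 5 8-allyl-5-(benzyloxy)-2-[4-(benzyloxy)phenyl]-7-hydroxy-4H-chromen-4-one
Product: 6 8-allyl-5-(benzyloxy)-2-[4-(benzyloxy)phenyl]-7-methoxy-4H-chromen-4-one
Conditions: MeI, K2CO3, acetone, reflux
Reagents that add atoms: iodomethane, CI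
Why: Williamson etherification of the only free phenol sets the 7''-methoxy group of unit 2 without any selectivity question.

**Step 5**
Reactants: 6 8-allyl-5-(benzyloxy)-2-[4-(benzyloxy)phenyl]-7-methoxy-4H-chromen-4-one
Product: 8 2-Fl8-acetaldehyde, via diol 7 (not isolated)
Conditions: OsO4 (cat.), NaIO4, 2,6-lutidine, dioxane/H2O, rt
Reagents that add atoms: osmium tetroxide, O=[Os](=O)(=O)=O; sodium periodate, [Na+].[O-]I(=O)(=O)=O
Why: In the Lemieux–Johnson oxidation the isolated terminal alkene is dihydroxylated and the diol is cleaved by periodate, while the push-pull C2''=C3'' bond of the flavone should react far more slowly with OsO4.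

**Step 6**
Reactants: 8 2-Fl8-acetaldehyde
Product: 9 2-Fl8-acetic acid
Conditions: NaClO2, NaH2PO4, 2-methyl-2-butene, t-BuOH/H2O, rt
Reagents that add atoms: sodium chlorite, [Na+].[O-]Cl=O
Why: The Pinnick oxidation converts the enolisable aldehyde into the acid without touching the ethers or the flavone, and the alkene scavenger traps hypochlorous acid before it can chlorinate the electron-rich rings.

**Step 7**
Reactants: 9 2-Fl8-acetic acid
Product: 10 methyl 2-Fl8-acetate
Conditions: MeI, K2CO3, DMF, rt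
Reagents that add atoms: iodomethane, CI
Why: SN2 alkylation of the carboxylate gives the methyl ester that serves first as enolate precursor and later as the lactone carbonyl; the carbonate base is too weak to deprotonate the benzylic position.

**Step 8**
Reactants: 10 methyl 2-Fl8-acetate; 11 diketene
Product: 13 3-Fl8-4-hydroxy-6-methyl-2H-pyran-2-one, via dioxo ester 12 (not isolated)
Conditions: LiN(SiMe3)2 (1.1 equiv), THF, −78 °C; then diketene, −78 to −30 °C; aq. HCl; then DBU, toluene, 80 °C; aq. HCl
Reagents that add atoms: none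
Why: Claisen-type C-acetoacetylation of the lithium ester enolate by diketene (opening of the β-lactone) should give the 3,5-dioxo ester, whose enol oxygen at chain C5 then lactonises onto the methyl ester under DBU to the 4-hydroxypyran-2-one; the silylamide base deprotonates the far more acidic arylacetate position and should leave the flavone untouched.

**Step 9**
Reactants: 14 (E)-4-methoxycinnamic acid
Product: 16 (E)-N-methoxy-3-(4-methoxyphenyl)-N-methylprop-2-enamide, via acyl imidazole 15 (not isolated)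
Conditions: 1,1'-carbonyldiimidazole, CH2Cl2, rt; then MeNH(OMe)·HCl, rt
Reagents that add atoms: N,O-dimethylhydroxylamine hydrochloride, CNOC.Cl
Why: Amide formation through the acyl imidazole gives the Weinreb amide, an acyl donor that takes up a carbanion once at the carbonyl carbon and is a poorer Michael acceptor than the corresponding ester.

**Step 10**
Reactants: 13 3-Fl8-4-hydroxy-6-methyl-2H-pyran-2-one; 16 (E)-N-methoxy-3-(4-methoxyphenyl)-N-methylprop-2-enamide
Product: 17 3-Fl8-4-hydroxy-6-[(E)-4-(4-methoxyphenyl)-2-oxobut-3-enyl]-2H-pyran-2-one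
Conditions: LiN(i-Pr)2 (2.2 equiv), THF, −78 °C; then amide 16, −78 to 0 °C; aq. HCl
Reagents that add atoms: none
Why: In this acylation of the pyranone dianion the 6-methyl carbanion (the 3-position is blocked by the aryl group) should add to the amide carbonyl, and the chelated tetrahedral adduct collapses to the enone only on acidic work-up, which prevents over-addition and proton quench by the product.

**Step 11**
Reactants: 17 3-Fl8-4-hydroxy-6-[(E)-4-(4-methoxyphenyl)-2-oxobut-3-enyl]-2H-pyran-2-one
Product: 19 (E)-1-(3-Fl8-2,4,6-trihydroxyphenyl)-3-(4-methoxyphenyl)prop-2-en-1-one, via triketo ester 18 (not isolated)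
Conditions: Mg(OMe)2 (excess), MeOH/THF, reflux, under argon; then cold 1 M HCl
Reagents that add atoms: none
Why: Methoxide from Mg(OMe)2 opens the lactone of 17 at its carbonyl to the magnesium-chelated methyl 3,5,7-trioxo ester 18; the enolate carbon between the 5- and 7-keto groups of the chain (future C4a) adds to the ester carbonyl (future C5) and methoxide leaves, so the C4a–C5 bond forms and the triketone enolises to aromatic ring A with the cinnamoyl group left as the chalcone. The closest known reaction type is the Claisen (Dieckmann-type) cyclisation of 3,5,7-triketo esters and of 6-(2-oxoalkyl)-4-hydroxypyran-2-ones to acylphloroglucinols under magnesium methoxide. Ring A closes in a 6-(enolendo)-exo-trig mode. No stereocentre is created, and the C6–C8'' axis, present since 13, stays unresolved. The step needs Claisen folding to win over aldol folding, Michael addition to the enone and plain re-lactonisation: the aldol mode would need the aryl-bearing carbon (future C6) as nucleophile and would leave a quaternary carbon that cannot aromatise, while magnesium chelation of the β-tricarbonyl array activates the ester and aromatisation makes the closure irreversible. The strongly basic medium should keep the product as the open chalcone phenoxide until the cold acidic quench.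

**Step 12**
Reactants: 19 (E)-1-(3-Fl8-2,4,6-trihydroxyphenyl)-3-(4-methoxyphenyl)prop-2-en-1-one
Product: 20 6-Fl8-5,7-dihydroxy-2-(4-methoxyphenyl)-4H-chromen-4-one
Conditions: I2 (10 mol %), DMSO, 130 °C
Reagents that add atoms: none
Why: The iodine/DMSO oxidative cyclisation of a 2'-hydroxychalcone (intramolecular oxa-Michael addition, then iodine-mediated dehydrogenation with DMSO as terminal oxidant) should close ring C mainly through the unhindered C6' hydroxyl (future O1), because the C2' hydroxyl is pressed by the neighbouring aryl group into the chelate with the carbonyl group; benzyl and methyl ethers are inert.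

**Step 13**
Reactants: 20 6-Fl8-5,7-dihydroxy-2-(4-methoxyphenyl)-4H-chromen-4-one
Product: 21 6-[5-hydroxy-2-(4-hydroxyphenyl)-7-methoxy-4-oxo-4H-chromen-8-yl]-5,7-dihydroxy-2-(4-methoxyphenyl)-4H-chromen-4-one (target)
Conditions: H2 (1 atm), Pd/C, THF/MeOH, rt
Reagents that add atoms: none
Why: Catalytic hydrogenolysis of the two benzyl aryl ethers frees the 5''- and 4'''-hydroxyls, while the methyl ethers and the flavone C2=C3 bonds should survive mild, monitored conditions.

**Compound list**

1 | apigenin | O=c1cc(-c2ccc(O)cc2)oc2cc(O)cc(O)c12 | starting material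
2 | allyl bromide | C=CCBr | starting material
3 | 7-(allyloxy)-5-hydroxy-2-(4-hydroxyphenyl)-4H-chromen-4-one | O=c1cc(-c2ccc(O)cc2)oc2cc(OCC=C)cc(O)c12 | intermediate
4 | 7-(allyloxy)-5-(benzyloxy)-2-[4-(benzyloxy)phenyl]-4H-chromen-4-one | O=c1cc(-c2ccc(OCc3ccccc3)cc2)oc2cc(OCC=C)cc(OCc3ccccc3)c12 | intermediate
5 | 8-allyl-5-(benzyloxy)-2-[4-(benzyloxy)phenyl]-7-hydroxy-4H-chromen-4-one | O=c1cc(-c2ccc(OCc3ccccc3)cc2)oc2c(CC=C)c(O)cc(OCc3ccccc3)c12 | intermediate
6 | 8-allyl-5-(benzyloxy)-2-[4-(benzyloxy)phenyl]-7-methoxy-4H-chromen-4-one | O=c1cc(-c2ccc(OCc3ccccc3)cc2)oc2c(CC=C)c(OC)cc(OCc3ccccc3)c12 | intermediate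
7 | 5-(benzyloxy)-2-[4-(benzyloxy)phenyl]-8-(2,3-dihydroxypropyl)-7-methoxy-4H-chromen-4-one (racemic diol) | O=c1cc(-c2ccc(OCc3ccccc3)cc2)oc2c(CC(O)CO)c(OC)cc(OCc3ccccc3)c12 | intermediate
8 | 2-Fl8-acetaldehyde | O=CCc1c(OC)cc(OCc2ccccc2)c2c(=O)cc(-c3ccc(OCc4ccccc4)cc3)oc12 | intermediate
9 | 2-Fl8-acetic acid | OC(=O)Cc1c(OC)cc(OCc2ccccc2)c2c(=O)cc(-c3ccc(OCc4ccccc4)cc3)oc12 | intermediate
10 | methyl 2-Fl8-acetate | COC(=O)Cc1c(OC)cc(OCc2ccccc2)c2c(=O)cc(-c3ccc(OCc4ccccc4)cc3)oc12 | intermediate
11 | diketene (4-methyleneoxetan-2-one) | C=C1CC(=O)O1 | starting material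
12 | methyl 2-Fl8-3,5-dioxohexanoate (racemic, dioxo ester) | COC(=O)C(C(=O)CC(C)=O)c1c(OC)cc(OCc2ccccc2)c2c(=O)cc(-c3ccc(OCc4ccccc4)cc3)oc12 | intermediate
13 | 3-Fl8-4-hydroxy-6-methyl-2H-pyran-2-one | CC1=CC(O)=C(c2c(OC)cc(OCc3ccccc3)c3c(=O)cc(-c4ccc(OCc5ccccc5)cc4)oc23)C(=O)O1 | intermediate
14 | (E)-4-methoxycinnamic acid | COc1ccc(/C=C/C(=O)O)cc1 | starting material
15 | (E)-1-(1H-imidazol-1-yl)-3-(4-methoxyphenyl)prop-2-en-1-one (acyl imidazole) | COc1ccc(/C=C/C(=O)n2ccnc2)cc1 | intermediate
16 | (E)-N-methoxy-3-(4-methoxyphenyl)-N-methylprop-2-enamide | COc1ccc(/C=C/C(=O)N(C)OC)cc1 | intermediate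
17 | 3-Fl8-4-hydroxy-6-[(E)-4-(4-methoxyphenyl)-2-oxobut-3-enyl]-2H-pyran-2-one | COc1ccc(/C=C/C(=O)CC2=CC(O)=C(c3c(OC)cc(OCc4ccccc4)c4c(=O)cc(-c5ccc(OCc6ccccc6)cc5)oc34)C(=O)O2)cc1 | intermediate
18 | methyl (E)-2-Fl8-9-(4-methoxyphenyl)-3,5,7-trioxonon-8-enoate (racemic, triketo ester) | COC(=O)C(C(=O)CC(=O)CC(=O)/C=C/c1ccc(OC)cc1)c1c(OC)cc(OCc2ccccc2)c2c(=O)cc(-c3ccc(OCc4ccccc4)cc3)oc12 | intermediate
19 | (E)-1-(3-Fl8-2,4,6-trihydroxyphenyl)-3-(4-methoxyphenyl)prop-2-en-1-one (2'-OH lies between the acyl and aryl groups) | COc1ccc(/C=C/C(=O)c2c(O)cc(O)c(-c3c(OC)cc(OCc4ccccc4)c4c(=O)cc(-c5ccc(OCc6ccccc6)cc5)oc34)c2O)cc1 | intermediate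
20 | 6-Fl8-5,7-dihydroxy-2-(4-methoxyphenyl)-4H-chromen-4-one (5'',4'''-di-O-benzyl ether of the target) | COc1ccc(-c2cc(=O)c3c(O)c(-c4c(OC)cc(OCc5ccccc5)c5c(=O)cc(-c6ccc(OCc7ccccc7)cc6)oc45)c(O)cc3o2)cc1 | intermediate
21 | 6-[5-hydroxy-2-(4-hydroxyphenyl)-7-methoxy-4-oxo-4H-chromen-8-yl]-5,7-dihydroxy-2-(4-methoxyphenyl)-4H-chromen-4-one | COc1ccc(-c2cc(=O)c3c(O)c(-c4c(OC)cc(O)c5c(=O)cc(-c6ccc(O)cc6)oc45)c(O)cc3o2)cc1 | target

**Step count.** Total: 13 steps. Longest linear sequence: 12 steps (steps 1–8 and 10–13 from apigenin); step 9 prepares the side-chain amide 16.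

**Steps most likely to fail**

1. Step 11. The opened chain may not fold by the Claisen mode: Michael addition of a chain methylene or of methoxide to the enone, return to the lactone, or base-induced opening of the pyranone ring of unit 2 could compete. The fallback separates the formation of ring A from the enone. It sets out from 13, whose dianion would be acylated with N-methoxy-N-methylacetamide to 3-Fl8-4-hydroxy-6-(2-oxopropyl)-2H-pyran-2-one F1. Mg(OMe)2 in MeOH would then cyclise this chain, which has no Michael acceptor, to 1-(3-Fl8-2,4,6-trihydroxyphenyl)ethanone F2. NaH/MOMCl would give its tris(methoxymethyl) ether F3, and Claisen–Schmidt condensation with 4-methoxybenzaldehyde (KOH, EtOH/THF) would give the tris(methoxymethyl) ether of the chalcone F4. HCl in MeOH would remove the acetals and return to the route at 19.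

2. Step 12. Ring C may close in part through the hindered 2'-hydroxyl, which would lead to the 8,8''-linked isomer; iodination of the free position of ring A is a further side process. The fallback fixes the regiochemistry by protection and sets out from 19. MOMCl (2 equiv)/i-Pr2NEt should alkylate the two unhindered phenols and leave the chelated, aryl-flanked one, giving the 4',6'-bis(methoxymethyl) ether F5. BnBr/K2CO3 would benzylate the remaining hydroxyl to the 2'-O-benzyl-4',6'-bis(methoxymethyl) ether F6. HCl/MeOH would give 2'-(benzyloxy)-4',6'-dihydroxychalcone F7, in which only the correct phenol can cyclise. I2/DMSO would give the 5,5'',4'''-tri-O-benzyl biflavone F8, and hydrogenolysis over Pd/C would return to the route at 21.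

3. Step 10. The carbanion may add in conjugate fashion to the unsaturated amide, the tetrahedral adduct may collapse early so that the acidic product quenches unreacted dianion, or metalation of the pyranone methyl group may be incomplete. The fallback brings in the side chain as an aldehyde, which reacts faster and at the carbonyl carbon and gives a non-acidic alkoxide adduct; it sets out from 13. Its dianion would add at −78 °C to the carbonyl group of (E)-4-methoxycinnamaldehyde to give 3-Fl8-4-hydroxy-6-[(E)-2-hydroxy-4-(4-methoxyphenyl)but-3-enyl]-2H-pyran-2-one F9. MnO2 oxidation of the allylic alcohol would return to the route at 17.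

**Further compounds**

F1 | step 11 | 3-Fl8-4-hydroxy-6-(2-oxopropyl)-2H-pyran-2-one | CC(=O)CC1=CC(O)=C(c2c(OC)cc(OCc3ccccc3)c3c(=O)cc(-c4ccc(OCc5ccccc5)cc4)oc23)C(=O)O1
F2 | step 11 | 1-(3-Fl8-2,4,6-trihydroxyphenyl)ethanone | CC(=O)c1c(O)cc(O)c(-c2c(OC)cc(OCc3ccccc3)c3c(=O)cc(-c4ccc(OCc5ccccc5)cc4)oc23)c1O
F3 | step 11 | 1-[3-Fl8-2,4,6-tris(methoxymethoxy)phenyl]ethanone | CC(=O)c1c(OCOC)cc(OCOC)c(-c2c(OC)cc(OCc3ccccc3)c3c(=O)cc(-c4ccc(OCc5ccccc5)cc4)oc23)c1OCOC
F4 | step 11 | (E)-1-[3-Fl8-2,4,6-tris(methoxymethoxy)phenyl]-3-(4-methoxyphenyl)prop-2-en-1-one | COc1ccc(/C=C/C(=O)c2c(OCOC)cc(OCOC)c(-c3c(OC)cc(OCc4ccccc4)c4c(=O)cc(-c5ccc(OCc6ccccc6)cc5)oc34)c2OCOC)cc1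
F5 | step 12 | (E)-1-[3-Fl8-2-hydroxy-4,6-bis(methoxymethoxy)phenyl]-3-(4-methoxyphenyl)prop-2-en-1-one | COc1ccc(/C=C/C(=O)c2c(OCOC)cc(OCOC)c(-c3c(OC)cc(OCc4ccccc4)c4c(=O)cc(-c5ccc(OCc6ccccc6)cc5)oc34)c2O)cc1
F6 | step 12 | (E)-1-[2-(benzyloxy)-3-Fl8-4,6-bis(methoxymethoxy)phenyl]-3-(4-methoxyphenyl)prop-2-en-1-one | COc1ccc(/C=C/C(=O)c2c(OCOC)cc(OCOC)c(-c3c(OC)cc(OCc4ccccc4)c4c(=O)cc(-c5ccc(OCc6ccccc6)cc5)oc34)c2OCc7ccccc7)cc1
F7 | step 12 | (E)-1-[2-(benzyloxy)-3-Fl8-4,6-dihydroxyphenyl]-3-(4-methoxyphenyl)prop-2-en-1-one | COc1ccc(/C=C/C(=O)c2c(O)cc(O)c(-c3c(OC)cc(OCc4ccccc4)c4c(=O)cc(-c5ccc(OCc6ccccc6)cc5)oc34)c2OCc7ccccc7)cc1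
F8 | step 12 | 5-(benzyloxy)-6-Fl8-7-hydroxy-2-(4-methoxyphenyl)-4H-chromen-4-one | COc1ccc(-c2cc(=O)c3c(OCc8ccccc8)c(-c4c(OC)cc(OCc5ccccc5)c5c(=O)cc(-c6ccc(OCc7ccccc7)cc6)oc45)c(O)cc3o2)cc1
F9 | step 10 | 3-Fl8-4-hydroxy-6-[(E)-2-hydroxy-4-(4-methoxyphenyl)but-3-enyl]-2H-pyran-2-one (racemic alcohol) | COc1ccc(/C=C/C(O)CC2=CC(O)=C(c3c(OC)cc(OCc4ccccc4)c4c(=O)cc(-c5ccc(OCc6ccccc6)cc5)oc34)C(=O)O2)cc1
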